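**Retrosynthetic overview**

1. Numbering: ring B is the oxane O1–C7(Me, ring A)–C8(OAc)–C9–C10(Br)–C11(Me2); ring A is the cyclohexane C1'(on C7)–C2'–C3'–C4'(Me, Cl)–C5'(Br)–C6'. The strategy rests on the ring A dihalide: C5'–Br cis and C4'–Cl trans to the C1' substituent, both equatorial with the C4' methyl axial, a pattern that Markovnikov trans-diaxial BrCl addition to the C4'=C5' alkene does not give.
2. Last disconnection (C5'–Br and C4'–Cl together): activation of the axial C5' hydroxyl of the trans-diaxial bromohydrin (C4'–Br axial), 1,2-shift of bromine through the bromonium ion on the face cis to C7, chloride capture at C4'. The bromohydrin comes from the 4',5'-epoxide trans to C7 (HBr), the epoxide from the ring A alkene.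
3. Ring B (formed second): O1–C11 and C10–Br by 6-endo bromoetherification of the C7 tertiary alcohol onto the C10=C11 alkene; that alkene is installed by cross-metathesis only after the Lewis-acid step.
4. C7 by Felkin–Anh methyl addition to the C7 ketone; ring A (formed first) by catalyst-controlled Diels–Alder of isoprene with the C8-silyloxy vinyl ketone; C8 from methyl (S)-glycidate.

Key step: step 13

Assumption: the facial sense of the two chiral catalysts (steps 5 and 11) is taken from the accepted transition-state models of their reaction classes; if either proved opposite on this substrate, the antipodal catalyst would be used with no other change.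

**Route**

Step 1
Reactants: 1 methyl (S)-glycidate; 2 vinylmagnesium bromide
Product: 3 methyl (2S)-2-hydroxypent-4-enoate
Conditions: CuBr·SMe2 (10 mol %), THF, −78 → −40 °C; aq. NH4Cl
Reagents that add atoms: none
Why: Copper-catalysed Grignard opening of the glycidic ester occurs at the terminal epoxide carbon (SN2, remote from the ester), so the chiral-pool stereocentre is untouched and becomes C8 (S).

Step 2
Reactants: 3 methyl (2S)-2-hydroxypent-4-enoate
Product: 4 methyl (2S)-2-[(tert-butyldimethylsilyl)oxy]pent-4-enoate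
Conditions: TBSCl, imidazole, DMF, rt
Reagents that add atoms: tert-butyldimethylsilyl chloride, CC(C)(C)[Si](C)(C)Cl
Why: Standard silylation of a secondary alcohol; the bulky, non-chelating silyl ether is what later enforces Felkin–Anh control at C7.

Step 3
Reactants: 4 methyl (2S)-2-[(tert-butyldimethylsilyl)oxy]pent-4-enoate
Product: 5 (2S)-2-[(tert-butyldimethylsilyl)oxy]-N-methoxy-N-methylpent-4-enamide
Conditions: MeNH(OMe)·HCl, iPrMgCl, THF, −20 → 0 °C
Reagents that add atoms: N,O-dimethylhydroxylamine hydrochloride, CNOC.Cl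
Why: Aminolysis of the ester by the magnesium amide (Weinreb amide formation) is fast at low temperature and should not epimerise the α-silyloxy centre.

Step 4
Reactants: 5 (2S)-2-[(tert-butyldimethylsilyl)oxy]-N-methoxy-N-methylpent-4-enamide; 2 vinylmagnesium bromide
Product: 6 (4S)-4-[(tert-butyldimethylsilyl)oxy]hepta-1,6-dien-3-one
Conditions: THF, −78 → 0 °C; inverse quench into cold aq. HCl
Reagents that add atoms: none
Why: Weinreb ketone synthesis: the stable magnesium chelate prevents over-addition, and the acidic quench keeps the liberated amine from adding to the vinyl ketone.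

Step 5
Reactants: 6 (4S)-4-[(tert-butyldimethylsilyl)oxy]hepta-1,6-dien-3-one; 7 isoprene
Product: 8 (2S)-2-[(tert-butyldimethylsilyl)oxy]-1-[(1R)-4-methylcyclohex-3-en-1-yl]pent-4-en-1-one
Conditions: (S)-o-tolyl-CBS-oxazaborolidine [(S)-3,3-diphenyl-1-(2-methylphenyl)tetrahydro-1H,3H-pyrrolo[1,2-c][1,3,2]oxazaborole] (20 mol %), HNTf2 (17 mol %), isoprene (5 equiv), CH2Cl2, −78 → −40 °C
Reagents that add atoms: none
Why: Oxazaborolidinium-catalysed Diels–Alder reaction of a vinyl ketone: the catalyst binds the carbonyl lone pair syn to the vinyl group, isoprene adds with para orientation to the Si face of C1' to set C1' (R), and the monosubstituted side-chain alkene is too weak a nucleophile to attack the activated enone.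

Step 6
Reactants: 8 (2S)-2-[(tert-butyldimethylsilyl)oxy]-1-[(1R)-4-methylcyclohex-3-en-1-yl]pent-4-en-1-one
Product: 9 (2S,3S)-3-[(tert-butyldimethylsilyl)oxy]-2-[(1R)-4-methylcyclohex-3-en-1-yl]hex-5-en-2-ol
Conditions: MeLi, CeCl3, THF, −78 °C
Reagents that add atoms: methyllithium, C[Li]
Why: Polar Felkin–Anh addition to an α-silyloxy ketone: the non-chelating C8–OSi bond stands perpendicular to the carbonyl and methyl enters anti to it, setting C7 (S) (chelation control would give the C7 epimer), while the weakly basic organocerium reagent should suppress enolisation at C1' and C8.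

Step 7
Reactants: 9 (2S,3S)-3-[(tert-butyldimethylsilyl)oxy]-2-[(1R)-4-methylcyclohex-3-en-1-yl]hex-5-en-2-ol; 10 2-methylbut-2-ene
Product: 11 (2S,3S)-3-[(tert-butyldimethylsilyl)oxy]-6-methyl-2-[(1R)-4-methylcyclohex-3-en-1-yl]hept-5-en-2-ol
Conditions: (H2IMes)(PCy3)Cl2Ru=CHPh (second-generation Grubbs catalyst, 5 mol %), 2-methylbut-2-ene/CH2Cl2, 40 °C
Reagents that add atoms: none
Why: Olefin cross-metathesis converts only the terminal alkene into the C10=C11 trisubstituted alkene, the trisubstituted ring A alkene being inert, and placing this step after the Diels–Alder keeps a nucleophilic trisubstituted alkene away from the Lewis-acid-activated enone.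

Step 8
Reactants: 11 (2S,3S)-3-[(tert-butyldimethylsilyl)oxy]-6-methyl-2-[(1R)-4-methylcyclohex-3-en-1-yl]hept-5-en-2-ol
Product: 12 tert-butyl{[(2S,3S,5S)-5-bromo-2,6,6-trimethyl-2-[(1R)-4-methylcyclohex-3-en-1-yl]oxan-3-yl]oxy}dimethylsilane
Conditions: NBS, (CF3)2CHOH, 4 Å MS, 0 °C
Reagents that add atoms: N-bromosuccinimide, O=C1CCC(=O)N1Br
Why: Bromoetherification: the reversibly formed bromonium ion of the C10=C11 alkene is captured by the C7 hydroxyl at tertiary C11 (6-endo, Markovnikov, anti addition) through a chair transition state with ring A and bromine equatorial and the silyloxy group axial, which closes ring B and sets C10 (S).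

Step 9
Reactants: 12 tert-butyl{[(2S,3S,5S)-5-bromo-2,6,6-trimethyl-2-[(1R)-4-methylcyclohex-3-en-1-yl]oxan-3-yl]oxy}dimethylsilane
Product: 13 (2S,3S,5S)-5-bromo-2,6,6-trimethyl-2-[(1R)-4-methylcyclohex-3-en-1-yl]oxan-3-ol
Conditions: HF·pyridine, THF/pyridine, 0 °C → rt
Reagents that add atoms: none
Why: Fluoride-mediated desilylation under buffered conditions; the equatorial C10 bromide has no antiperiplanar hydrogen and should not eliminate.

Step 10
Reactants: 13 (2S,3S,5S)-5-bromo-2,6,6-trimethyl-2-[(1R)-4-methylcyclohex-3-en-1-yl]oxan-3-ol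
Product: 14 (2S,3S,5S)-5-bromo-2,6,6-trimethyl-2-[(1R)-4-methylcyclohex-3-en-1-yl]oxan-3-yl acetate
Conditions: Ac2O, DMAP, pyridine, CH2Cl2, rt
Reagents that add atoms: acetic anhydride, CC(=O)OC(C)=O
Why: DMAP-catalysed acylation of the hindered axial C8 alcohol installs the acetate of the target before any other hydroxyl is present.

Step 11
Reactants: 14 (2S,3S,5S)-5-bromo-2,6,6-trimethyl-2-[(1R)-4-methylcyclohex-3-en-1-yl]oxan-3-yl acetate
Product: 15 (2S,3S,5S)-5-bromo-2,6,6-trimethyl-2-[(1S,3R,6R)-6-methyl-7-oxabicyclo[4.1.0]heptan-3-yl]oxan-3-yl acetate (4',5'-epoxide with oxygen trans to C7; 4'R,5'S)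
Conditions: 1,2:4,5-di-O-isopropylidene-β-L-erythro-2,3-hexodiulo-2,6-pyranose (L-fructose-derived Shi ketone, 30 mol %), KHSO5 (as 2KHSO5·KHSO4·K2SO4), K2CO3, Bu4NHSO4, MeCN/dimethoxymethane, aq. Na2B4O7 buffer (pH 10.5), 0 °C
Reagents that add atoms: potassium peroxymonosulfate, [K+].[O-]S(=O)(=O)OO
Why: Shi epoxidation: the chiral dioxirane transfers oxygen through a spiro transition state under reagent control, and the L-series ketone should attack the face opposite to that used by the D-series ketone on 1-substituted cyclohexenes, i.e. the face trans to C7, which the substrate itself does not differentiate.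

Step 12
Reactants: 15 (4',5'-epoxide trans to C7)
Product: 16 (2S,3S,5S)-5-bromo-2-[(1R,3S,4S)-4-bromo-3-hydroxy-4-methylcyclohexyl]-2,6,6-trimethyloxan-3-yl acetate (trans-diaxial bromohydrin: C4'–Br axial and cis to C7, C5'–OH axial and trans to C7)
Conditions: 48 % aq. HBr, CH2Cl2, −20 → 0 °C; used without delay
Reagents that add atoms: hydrogen bromide, Br
Why: Acid-mediated epoxide opening in which the Fürst–Plattner trans-diaxial pathway and Markovnikov attack coincide for this epoxide diastereomer, so bromide enters at tertiary C4' with inversion and the C5'–O bond is retained.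

Step 13
Reactants: 16 (trans-diaxial bromohydrin)
Product: 19 acetylcaespitol, via C5' triflate 17 (not isolated), via bromonium triflate 18 (not isolated)
Conditions: Tf2O, 2,6-di-tert-butyl-4-methylpyridine, CH2Cl2, −78 °C; then Et4NCl (5 equiv), −78 → −20 °C
Reagents that add atoms: tetraethylammonium chloride, CC[N+](CC)(CC)CC.[Cl-]
Why: Triflation of the axial C5' hydroxyl gives 17, whose C5'–O bond is antiperiplanar to the axial C4'–Br bond in the chair fixed by the equatorial C1' substituent, so ionisation proceeds with backside participation of bromine to give bromonium ion 18 only on the face cis to C7, and chloride then opens 18 at C4' from the opposite face. The closest known reaction type is the bromonium-mediated (anchimerically assisted) substitution of trans-2-bromocyclohexyl sulfonates and trans-diaxial bromohydrins, here with a 1,2-shift of bromine because the nucleophile enters at the other carbon. No ring is closed. C5' is set by inversion (bromine arrives anti to the departing triflate and ends cis to the C1' substituent) and C4' by inversion (chloride arrives anti to bromine, ends trans to the C1' substituent and leaves the methyl axial), both fixed by the configuration of 16 and the stereospecificity of the two anti displacements. The step needs capture at tertiary C4' (a twist-boat opening that leads to the diequatorial dihalide) in preference to the chair-like diaxial opening at C5' and to attack of chloride on bromine; what should secure it is the unsymmetrical trisubstituted bromonium ion, whose positive charge is concentrated on the methyl-bearing C4', the same bias that makes nucleophilic opening of 1-methylcyclohexene bromonium ions Markovnikov. The product has bromine and chlorine gauche and cannot re-ionise with bromine assistance, so it should persist, whereas the 4'-bromo-5'-chloro diaxial isomer is not expected to isomerise to it and would have to be separated.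

**Compound list**

1 | methyl (2S)-oxirane-2-carboxylate (methyl (S)-glycidate) | COC(=O)[C@@H]1CO1 | starting material
2 | vinylmagnesium bromide | C=C[Mg]Br | starting material
3 | methyl (2S)-2-hydroxypent-4-enoate | COC(=O)[C@@H](O)CC=C | intermediate
4 | methyl (2S)-2-[(tert-butyldimethylsilyl)oxy]pent-4-enoate | COC(=O)[C@@H](O[Si](C)(C)C(C)(C)C)CC=C | intermediate
5 | (2S)-2-[(tert-butyldimethylsilyl)oxy]-N-methoxy-N-methylpent-4-enamide | CON(C)C(=O)[C@@H](O[Si](C)(C)C(C)(C)C)CC=C | intermediate
6 | (4S)-4-[(tert-butyldimethylsilyl)oxy]hepta-1,6-dien-3-one | C=CC(=O)[C@@H](O[Si](C)(C)C(C)(C)C)CC=C | intermediate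
7 | isoprene | C=CC(C)=C | starting material
8 | (2S)-2-[(tert-butyldimethylsilyl)oxy]-1-[(1R)-4-methylcyclohex-3-en-1-yl]pent-4-en-1-one | CC1=CC[C@@H](CC1)C(=O)[C@@H](O[Si](C)(C)C(C)(C)C)CC=C | intermediate
9 | (2S,3S)-3-[(tert-butyldimethylsilyl)oxy]-2-[(1R)-4-methylcyclohex-3-en-1-yl]hex-5-en-2-ol | CC1=CC[C@@H](CC1)[C@](C)(O)[C@@H](O[Si](C)(C)C(C)(C)C)CC=C | intermediate
10 | 2-methylbut-2-ene | CC=C(C)C | starting material
11 | (2S,3S)-3-[(tert-butyldimethylsilyl)oxy]-6-methyl-2-[(1R)-4-methylcyclohex-3-en-1-yl]hept-5-en-2-ol | CC1=CC[C@@H](CC1)[C@](C)(O)[C@@H](O[Si](C)(C)C(C)(C)C)CC=C(C)C | intermediate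
12 | tert-butyl{[(2S,3S,5S)-5-bromo-2,6,6-trimethyl-2-[(1R)-4-methylcyclohex-3-en-1-yl]oxan-3-yl]oxy}dimethylsilane | CC(C)(C)[Si](C)(C)O[C@H]1C[C@H](Br)C(C)(C)O[C@@]1(C)[C@@H]1CCC(C)=CC1 | intermediate
13 | (2S,3S,5S)-5-bromo-2,6,6-trimethyl-2-[(1R)-4-methylcyclohex-3-en-1-yl]oxan-3-ol | O[C@H]1C[C@H](Br)C(C)(C)O[C@@]1(C)[C@@H]1CCC(C)=CC1 | intermediate
14 | (2S,3S,5S)-5-bromo-2,6,6-trimethyl-2-[(1R)-4-methylcyclohex-3-en-1-yl]oxan-3-yl acetate | CC(=O)O[C@H]1C[C@H](Br)C(C)(C)O[C@@]1(C)[C@@H]1CCC(C)=CC1 | intermediate
15 | (2S,3S,5S)-5-bromo-2,6,6-trimethyl-2-[(1S,3R,6R)-6-methyl-7-oxabicyclo[4.1.0]heptan-3-yl]oxan-3-yl acetate (epoxide oxygen trans to C7) | CC(=O)O[C@H]1C[C@H](Br)C(C)(C)O[C@@]1(C)[C@@H]1CC[C@@]2(C)O[C@H]2C1 | intermediate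
16 | (2S,3S,5S)-5-bromo-2-[(1R,3S,4S)-4-bromo-3-hydroxy-4-methylcyclohexyl]-2,6,6-trimethyloxan-3-yl acetate (trans-diaxial bromohydrin, key-step precursor) | CC(=O)O[C@H]1C[C@H](Br)C(C)(C)O[C@@]1(C)[C@@H]1CC[C@](C)(Br)[C@@H](O)C1 | intermediate
17 | C5' triflate of 16 | CC(=O)O[C@H]1C[C@H](Br)C(C)(C)O[C@@]1(C)[C@@H]1CC[C@](C)(Br)[C@@H](OS(=O)(=O)C(F)(F)F)C1 | intermediate
18 | 4',5'-bromonium ion on the face cis to C7, triflate salt | CC(=O)O[C@H]1C[C@H](Br)C(C)(C)O[C@@]1(C)[C@@H]1CC[C@]2(C)[Br+][C@@H]2C1.[O-]S(=O)(=O)C(F)(F)F | intermediate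
19 | acetylcaespitol, (2S,3S,5S)-5-bromo-2-[(1R,3R,4R)-3-bromo-4-chloro-4-methylcyclohexyl]-2,6,6-trimethyloxan-3-yl acetate | CC(=O)O[C@H]1C[C@H](Br)C(C)(C)O[C@@]1(C)[C@@H]1CC[C@@](C)(Cl)[C@H](Br)C1 | target

**Step count and risks**

Total step count: 13. Longest linear sequence: 13 steps (from methyl (S)-glycidate 1).

Steps most likely to fail:

1. Step 13. Chloride may open the bromonium ion at secondary C5' through the chair-like diaxial pathway, may attack bromine and return alkene 14 with BrCl (which would re-add through the other bromonium ion), or the cation may lose a proton. The fallback sets out from bromohydrin 16 and comes back at 19. Triflate 17, made as in step 13, is solvolysed in wet THF instead of being treated with chloride. Water then captures bromonium ion 18: attack at C5' only regenerates 16, which is recycled, while attack at C4' gives the trans-diequatorial bromohydrin (2S,3S,5S)-5-bromo-2-[(1R,3R,4R)-3-bromo-4-hydroxy-4-methylcyclohexyl]-2,6,6-trimethyloxan-3-yl acetate F1. F1 is converted into 19 with SOCl2 in Et2O at 0 °C; the tertiary chlorosulfite should ionise at C4' and collapse there with retention (SNi), with the C5' bromine holding the opposite face. The departing group is thus moved to the carbon that must receive chlorine.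

2. Step 8. Ring closure may go 5-exo at C10 to a tetrahydrofuran with a tertiary bromide, and Br+ may be diverted to the ring A alkene with transannular capture by the C7 hydroxyl. The fallback sets out from alcohol 11 and comes back at 12. Cyclisation with Hg(OCOCF3)2 in MeNO2 at 0 °C should put mercury only on the less substituted carbon C10 and oxygen on C11, and oxymercuration is reversible, so the six-membered organomercurial, the C10 trifluoroacetoxymercurio analogue of 12 F2, should result. Brominolysis of F2 (Br2, LiBr, pyridine, 0 °C) then gives 12; any C10 epimer from this radical step would be removed by chromatography.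

3. Step 5. Facial selectivity may be poor if catalyst and the C8 stereocentre do not cooperate, and the C1' epimer would be very hard to separate. The fallback sets out from isoprene 7 and comes back at ketone 8; it fixes C1' with a covalent auxiliary before C8 exists. The Et2AlCl-promoted Diels–Alder of 7 with (S)-3-acryloyl-4-benzyloxazolidin-2-one F3 (CH2Cl2, −100 °C; chelated s-cis imide, diene anti to benzyl) gives the crystalline imide (S)-4-benzyl-3-[(R)-4-methylcyclohex-3-ene-1-carbonyl]oxazolidin-2-one F4. AlMe3/MeNH(OMe)·HCl converts F4 into the Weinreb amide (R)-N-methoxy-N,4-dimethylcyclohex-3-ene-1-carboxamide F5, and commercial but-3-enylmagnesium bromide gives the ketone 1-[(R)-4-methylcyclohex-3-en-1-yl]pent-4-en-1-one F6. Kinetic enolisation on the methylene side (NaN(SiMe3)2, THF, −78 °C) and hydroxylation with (camphorsulfonyl)oxaziridine (enantiomer chosen for 8S, the sense to be established on the first run) gives (S)-2-hydroxy-1-[(R)-4-methylcyclohex-3-en-1-yl]pent-4-en-1-one F7. TBSOTf/2,6-lutidine then returns 8.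

Further compounds
F1 | step 13 | (2S,3S,5S)-5-bromo-2-[(1R,3R,4R)-3-bromo-4-hydroxy-4-methylcyclohexyl]-2,6,6-trimethyloxan-3-yl acetate | CC(=O)O[C@H]1C[C@H](Br)C(C)(C)O[C@@]1(C)[C@@H]1CC[C@@](C)(O)[C@H](Br)C1
F2 | step 8 | C10 trifluoroacetoxymercurio analogue of 12 | CC(C)(C)[Si](C)(C)O[C@H]1C[C@H]([Hg]OC(=O)C(F)(F)F)C(C)(C)O[C@@]1(C)[C@@H]1CCC(C)=CC1
F3 | step 5 | (S)-3-acryloyl-4-benzyloxazolidin-2-one | C=CC(=O)N1[C@@H](Cc2ccccc2)COC1=O
F4 | step 5 | (S)-4-benzyl-3-[(R)-4-methylcyclohex-3-ene-1-carbonyl]oxazolidin-2-one | CC1=CC[C@@H](CC1)C(=O)N1[C@@H](Cc2ccccc2)COC1=O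
F5 | step 5 | (R)-N-methoxy-N,4-dimethylcyclohex-3-ene-1-carboxamide | CC1=CC[C@@H](CC1)C(=O)N(C)OC
F6 | step 5 | 1-[(R)-4-methylcyclohex-3-en-1-yl]pent-4-en-1-one | CC1=CC[C@@H](CC1)C(=O)CCC=C
F7 | step 5 | (S)-2-hydroxy-1-[(R)-4-methylcyclohex-3-en-1-yl]pent-4-en-1-one | CC1=CC[C@@H](CC1)C(=O)[C@@H](O)CC=C
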